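The furofuran is cut through ring 1 (C1–C2–O3–C4–C5): the C2–O3–C4 triad maps onto a carbonyl ylide and the C1–C5 edge onto an alkene. A guaiacyl-type ylide, freed by fluoride from an α-chloro (trimethylsilyl)methyl ether, is added to the C1=C5 bond of an (S)-5-aryl butenolide in which C6 and its trioxygenated aryl group are already in place. This single operation forms C1–C2 and C4–C5, closes ring 1 cis-fused to the lactone and sets C1, C2 and C5 from C6. The lactone carbonyl becomes C8: reduction, closure of ring 2 (C5–C6–O7–C8–C1) with retention at C6 and debenzylation complete the target.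

Key step: step 7

Remark on numbering: atoms are numbered as in 3,7-dioxabicyclo[3.3.0]octane (C1 and C5 ring-fusion carbons, C2 the guaiacyl carbon, C6 the carbon of the trioxygenated aryl group, C4 and C8 the methylenes). The target is (1R,2S,5R,6S) with both aryl groups exo.

Step 1
Reactants: 1 3-hydroxy-4,5-dimethoxybenzaldehyde
Product: 2 3-(benzyloxy)-4,5-dimethoxybenzaldehyde
Conditions: BnBr, K2CO3, DMF, rt
Reagents that add atoms: benzyl bromide, BrCc1ccccc1
Why: Williamson ether synthesis, in which the phenoxide displaces bromide from benzyl bromide while the aldehyde is inert to K2CO3.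

Step 2
Reactants: 2 3-(benzyloxy)-4,5-dimethoxybenzaldehyde; 3 vinylmagnesium bromide
Product: 4 rac-1-[3-(benzyloxy)-4,5-dimethoxyphenyl]prop-2-en-1-ol
Conditions: THF, −78 to 0 °C; then aq. NH4Cl
Reagents that add atoms: none
Why: Grignard 1,2-addition to the aryl aldehyde gives the secondary allylic alcohol; the new stereocenter (future C6) forms racemic and is resolved in the next step.

Step 3
Reactants: 4 rac-1-[3-(benzyloxy)-4,5-dimethoxyphenyl]prop-2-en-1-ol
Product: 5 (S)-1-[3-(benzyloxy)-4,5-dimethoxyphenyl]prop-2-en-1-ol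
Conditions: Burkholderia cepacia lipase (Amano PS, immobilised), vinyl acetate, MTBE, 30 °C, stopped just past half conversion; chromatography
Reagents that add atoms: none
Why: Lipase-catalysed kinetic resolution by transesterification: by the Kazlauskas rule (aryl large, vinyl medium) the R alcohol is acetylated and the S alcohol is left, its enantiopurity rising as conversion passes one half, so C6 is fixed here.

Step 4
Reactants: 5 (S)-1-[3-(benzyloxy)-4,5-dimethoxyphenyl]prop-2-en-1-ol; 6 acryloyl chloride
Product: 7 (S)-1-[3-(benzyloxy)-4,5-dimethoxyphenyl]prop-2-en-1-yl prop-2-enoate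
Conditions: Et3N, CH2Cl2, −20 to 0 °C
Reagents that add atoms: none
Why: Ester formation from the acid chloride and amine base leaves the C–O bond of the stereocenter intact, so the S configuration is retained; low temperature and base suppress ionisation of the benzylic allylic ester.

Step 5
Reactants: 7 (S)-1-[3-(benzyloxy)-4,5-dimethoxyphenyl]prop-2-en-1-yl prop-2-enoate
Product: 8 (S)-5-[3-(benzyloxy)-4,5-dimethoxyphenyl]furan-2(5H)-one
Conditions: second-generation Grubbs catalyst (H2IMes)(PCy3)Cl2Ru=CHPh (5 mol%), CH2Cl2 (0.01 M), reflux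
Reagents that add atoms: none
Why: Ring-closing metathesis of the acrylate and vinyl groups releases ethylene and closes the unsaturated five-membered lactone; neither C6 nor the benzyl ether is touched.

Step 6
Reactants: 9 4-(benzyloxy)-3-methoxybenzaldehyde; 10 (trimethylsilyl)methanol
Product: 11 racemic α-chloro-4-(benzyloxy)-3-methoxybenzyl (trimethylsilyl)methyl ether
Conditions: dry HCl (g), CH2Cl2, CaCl2, −10 °C; filtered and concentrated under argon, used crude at once
Reagents that add atoms: hydrogen chloride, Cl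
Why: Classical α-chloro ether synthesis (acid-mediated condensation of aldehyde and alcohol with chloride capture, water taken up by CaCl2); the benzyl ether and the C–Si bond survive cold HCl, and the racemic stereocenter is erased when the ylide forms.

Step 7
Reactants: 8 (S)-5-[3-(benzyloxy)-4,5-dimethoxyphenyl]furan-2(5H)-one; 11 racemic α-chloro-4-(benzyloxy)-3-methoxybenzyl (trimethylsilyl)methyl ether
Product: 13 (1S,2S,5R,6S)-2-[4-(benzyloxy)-3-methoxyphenyl]-6-[3-(benzyloxy)-4,5-dimethoxyphenyl]-3,7-dioxabicyclo[3.3.0]octan-8-one, via carbonyl ylide 12 (not isolated)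
Conditions: CsF (dried, 4 equiv), MeCN, 0 °C to rt; 11 (2 equiv) added slowly to 8 and CsF
Reagents that add atoms: none
Why: Fluoride attacks silicon of 11 as chloride departs (ionisation is eased by the para benzyloxy group, which is why that donor ether is kept), and the resulting non-stabilised ylide 12 adds in a concerted suprafacial 1,3-dipolar cycloaddition to the electron-poor C1=C5 bond of 8; this is the known fluoride-induced carbonyl-ylide [3+2] reaction of α-chloro silylmethyl ethers with acceptor alkenes. Ring 1 is closed in the two-bond [3+2] mode (C1–C2 and C4–C5 together), so it can only be cis-fused to the lactone. C1 and C5 are set by approach of the dipole to the face of the butenolide opposite the C6 aryl group, the usual sense for 5-substituted furan-2(5H)-ones. C2 is set by the exo transition state, in which the ylide aryl group (anti across C2–O3) sits over H1 and away from the C8 carbonyl. The regiochemistry needed (CH2 terminus to the β-carbon C5, benzylic terminus to C1) follows from the larger HOMO coefficient at the unsubstituted ylide carbon and the larger LUMO coefficient at C5. Of the three selectivities, facial and regiochemical control are secured by the substrate, while exo placement is the least certain and any C2 epimer would be removed by chromatography at this stage.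

Step 8
Reactants: 13 (1S,2S,5R,6S)-2-[4-(benzyloxy)-3-methoxyphenyl]-6-[3-(benzyloxy)-4,5-dimethoxyphenyl]-3,7-dioxabicyclo[3.3.0]octan-8-one
Product: 14 [(2S,3R,4R)-2-[4-(benzyloxy)-3-methoxyphenyl]-4-{(S)-[3-(benzyloxy)-4,5-dimethoxyphenyl](hydroxy)methyl}oxolan-3-yl]methanol
Conditions: LiAlH4, THF, 0 °C; then H2O, aq. NaOH, H2O
Reagents that add atoms: none
Why: Hydride reduction of the lactone (acyl C–O cleavage) gives the primary C8 alcohol and the free C6 benzylic hydroxyl without breaking any bond to a stereocenter; ethers and benzyl groups are inert to LiAlH4.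

Step 9
Reactants: 14 [(2S,3R,4R)-2-[4-(benzyloxy)-3-methoxyphenyl]-4-{(S)-[3-(benzyloxy)-4,5-dimethoxyphenyl](hydroxy)methyl}oxolan-3-yl]methanol
Product: 16 (1R,2S,5R,6S)-2-[4-(benzyloxy)-3-methoxyphenyl]-6-[3-(benzyloxy)-4,5-dimethoxyphenyl]-3,7-dioxabicyclo[3.3.0]octane, via primary mesylate 15 (not isolated)
Conditions: MsCl (1.1 equiv), pyridine, CH2Cl2, 0 °C to rt
Reagents that add atoms: methanesulfonyl chloride, CS(=O)(=O)Cl (its atoms are held in 15 only and leave on ring closure)
Why: Selective sulfonylation of the primary C8 hydroxyl is followed by intramolecular Williamson etherification (5-exo-tet) by the C6 hydroxyl, so the C6–O bond is never broken and C6 keeps its configuration; ring 2 can only form cis-fused.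

Step 10
Reactants: 16 (1R,2S,5R,6S)-2-[4-(benzyloxy)-3-methoxyphenyl]-6-[3-(benzyloxy)-4,5-dimethoxyphenyl]-3,7-dioxabicyclo[3.3.0]octane
Product: 17 (1R,2S,5R,6S)-2-(4-hydroxy-3-methoxyphenyl)-6-(3-hydroxy-4,5-dimethoxyphenyl)-3,7-dioxabicyclo[3.3.0]octane (CNP0324902.1)
Conditions: H2 (1 atm), 10% Pd/C, EtOAc, rt, stopped at uptake of two equivalents of H2
Reagents that add atoms: none
Why: Catalytic hydrogenolysis cleaves the two aryl benzyl ethers far faster than the hindered ring benzylic C–O bonds in a neutral aprotic solvent (as in the debenzylation of benzylated flavan-3-ols), so all four stereocenters are untouched.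

Compound list
1 | 3-hydroxy-4,5-dimethoxybenzaldehyde | COc1cc(C=O)cc(O)c1OC | starting material
2 | 3-(benzyloxy)-4,5-dimethoxybenzaldehyde | COc1cc(C=O)cc(OCc2ccccc2)c1OC | intermediate
3 | vinylmagnesium bromide | C=C[Mg]Br | starting material
4 | rac-1-[3-(benzyloxy)-4,5-dimethoxyphenyl]prop-2-en-1-ol | C=CC(O)c1cc(OCc2ccccc2)c(OC)c(OC)c1 | intermediate
5 | (S)-1-[3-(benzyloxy)-4,5-dimethoxyphenyl]prop-2-en-1-ol | C=C[C@@H](c1cc(OCc2ccccc2)c(OC)c(OC)c1)O | intermediate
6 | acryloyl chloride | C=CC(=O)Cl | starting material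
7 | (S)-1-[3-(benzyloxy)-4,5-dimethoxyphenyl]prop-2-en-1-yl prop-2-enoate | C=C[C@@H](c1cc(OCc2ccccc2)c(OC)c(OC)c1)OC(=O)C=C | intermediate
8 | (S)-5-[3-(benzyloxy)-4,5-dimethoxyphenyl]furan-2(5H)-one | O=C1C=C[C@@H](c2cc(OCc3ccccc3)c(OC)c(OC)c2)O1 | intermediate
9 | 4-(benzyloxy)-3-methoxybenzaldehyde | COc1cc(C=O)ccc1OCc1ccccc1 | starting material
10 | (trimethylsilyl)methanol | C[Si](C)(C)CO | starting material
11 | racemic α-chloro-4-(benzyloxy)-3-methoxybenzyl (trimethylsilyl)methyl ether | COc1cc(C(Cl)OC[Si](C)(C)C)ccc1OCc1ccccc1 | intermediate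
12 | carbonyl ylide, 4-(benzyloxy)-3-methoxybenzylidene(methylenide)oxonium | COc1cc(C=[O+][CH2-])ccc1OCc1ccccc1 | intermediate (not isolated)
13 | (1S,2S,5R,6S)-2-[4-(benzyloxy)-3-methoxyphenyl]-6-[3-(benzyloxy)-4,5-dimethoxyphenyl]-3,7-dioxabicyclo[3.3.0]octan-8-one | COc1cc([C@H]2OC[C@H]3[C@@H]2C(=O)O[C@@H]3c2cc(OCc3ccccc3)c(OC)c(OC)c2)ccc1OCc1ccccc1 | intermediate
14 | [(2S,3R,4R)-2-[4-(benzyloxy)-3-methoxyphenyl]-4-{(S)-[3-(benzyloxy)-4,5-dimethoxyphenyl](hydroxy)methyl}oxolan-3-yl]methanol | COc1cc([C@H]2OC[C@H]([C@H](O)c3cc(OCc4ccccc4)c(OC)c(OC)c3)[C@@H]2CO)ccc1OCc1ccccc1 | intermediate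
15 | [(2S,3R,4R)-2-[4-(benzyloxy)-3-methoxyphenyl]-4-{(S)-[3-(benzyloxy)-4,5-dimethoxyphenyl](hydroxy)methyl}oxolan-3-yl]methyl methanesulfonate | COc1cc([C@H]2OC[C@H]([C@H](O)c3cc(OCc4ccccc4)c(OC)c(OC)c3)[C@@H]2COS(C)(=O)=O)ccc1OCc1ccccc1 | intermediate (not isolated)
16 | (1R,2S,5R,6S)-2-[4-(benzyloxy)-3-methoxyphenyl]-6-[3-(benzyloxy)-4,5-dimethoxyphenyl]-3,7-dioxabicyclo[3.3.0]octane | COc1cc([C@H]2OC[C@H]3[C@@H]2CO[C@@H]3c2cc(OCc3ccccc3)c(OC)c(OC)c2)ccc1OCc1ccccc1 | intermediate
17 | (1R,2S,5R,6S)-2-(4-hydroxy-3-methoxyphenyl)-6-(3-hydroxy-4,5-dimethoxyphenyl)-3,7-dioxabicyclo[3.3.0]octane (CNP0324902.1) | COc1cc([C@H]2OC[C@H]3[C@@H]2CO[C@@H]3c2cc(O)c(OC)c(OC)c2)ccc1O | target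

Total step count: 10. Longest linear sequence: 9 steps (steps 1–5 and 7–10); step 6 is a one-step side branch.

Steps most likely to fail

Step 7. Three processes threaten it. Fluoride can act as a base at the acidic benzylic C6–H of the butenolide, which would racemise it or move the double bond. The chloro ether can be lost to moisture before the ylide forms. The preference for the exo transition state at C2 may be weak. The fallback builds ring 1 in two bond-forming stages without fluoride, sets out from 8 and returns at 13. Benzophenone-sensitised photoaddition of methanol to 8 (MeOH, hν 350 nm) delivers the hydroxymethyl radical to C5 anti to the aryl group and gives (4R,5S)-5-[3-(benzyloxy)-4,5-dimethoxyphenyl]-4-(hydroxymethyl)oxolan-2-one F1. F1, aldehyde 9 and dry HCl (CH2Cl2, CaCl2, −10 °C) give the α-chloro ether F2. LiN(SiMe3)2 in THF at −78 °C then forms the lactone enolate, which is alkylated at C1 by the tethered chloro ether (5-exo-tet, necessarily cis to the tether), closing ring 1 and giving 13.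

Step 6. The para-alkoxybenzylic chloro ether may ionise and hydrolyse during preparation or concentration, and unconverted aldehyde would itself trap the ylide in step 7. The fallback replaces the aqueous equilibrium by an anhydrous acetal cleavage, sets out from 9 and 10 and returns at 11. Acetalisation of 9 with 10 (2.5 equiv, cat. pyridinium p-toluenesulfonate, toluene, Dean–Stark) gives 4-(benzyloxy)-3-methoxybenzaldehyde bis[(trimethylsilyl)methyl] acetal F3, which can be purified on base-washed silica and stored. Acetyl chloride with cat. ZnBr2 (CH2Cl2, 0 °C) then exchanges one alkoxy group for chloride just before use, giving 11 beside an inert ester.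

Step 5. Ring closure of the electron-poor acrylate may be slow, so that dimerisation by cross-metathesis and loss of catalyst through ester chelation compete. The fallback avoids metathesis and the resolution altogether, sets out from 2 and returns at 8. Catalytic asymmetric addition of methyl propiolate to 2 (Et2Zn, Ti(OiPr)4, the BINOL enantiomer that gives the R carbinol, configuration to be confirmed by Mosher analysis) gives methyl (R)-4-[3-(benzyloxy)-4,5-dimethoxyphenyl]-4-hydroxybut-2-ynoate F4. Semi-hydrogenation (H2, Pd/CaCO3 poisoned with Pb(OAc)2, quinoline, EtOAc) gives methyl (S,Z)-4-[3-(benzyloxy)-4,5-dimethoxyphenyl]-4-hydroxybut-2-enoate F5, which lactonises on standing or with cat. pyridinium p-toluenesulfonate to 8.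

Further compounds
F1 | step 7 | (4R,5S)-5-[3-(benzyloxy)-4,5-dimethoxyphenyl]-4-(hydroxymethyl)oxolan-2-one | OC[C@H]1CC(=O)O[C@@H]1c1cc(OCc2ccccc2)c(OC)c(OC)c1
F2 | step 7 | (4R,5S)-5-[3-(benzyloxy)-4,5-dimethoxyphenyl]-4-({[4-(benzyloxy)-3-methoxyphenyl](chloro)methoxy}methyl)oxolan-2-one (epimers at the chloro carbon) | COc1cc(C(Cl)OC[C@H]2CC(=O)O[C@@H]2c2cc(OCc3ccccc3)c(OC)c(OC)c2)ccc1OCc1ccccc1
F3 | step 6 | 4-(benzyloxy)-3-methoxybenzaldehyde bis[(trimethylsilyl)methyl] acetal | COc1cc(C(OC[Si](C)(C)C)OC[Si](C)(C)C)ccc1OCc1ccccc1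
F4 | step 5 | methyl (R)-4-[3-(benzyloxy)-4,5-dimethoxyphenyl]-4-hydroxybut-2-ynoate | COC(=O)C#C[C@@H](c1cc(OCc2ccccc2)c(OC)c(OC)c1)O
F5 | step 5 | methyl (S,Z)-4-[3-(benzyloxy)-4,5-dimethoxyphenyl]-4-hydroxybut-2-enoate | COC(=O)/C=C\[C@@H](c1cc(OCc2ccccc2)c(OC)c(OC)c1)O
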